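The numbers in the tables were generated by integration with constants of no real substance; scatter was added.

Slowness is what you watch here. On the list of suspects, first end groups meeting second end groups make links (rate constant k1), and first end groups meeting links eat them (rate constant k2).

| flask | first end groups | second end groups | remark | time |
|---|---|---|---|---|
| alder | 0.11 M | 0.242 M | run made earlier |  |
| cedar | 0.39 M | 0.242 M | run made earlier |  |
| larch | 0.23 M | 0.36 M | run made earlier |  |
| Tuesday's | 0.12 M | 0.150 M |  | 12 h |
| Sunday's | 0.15 M | 0.242 M |  | 12 h |
| Saturday's | 0.080 M | 0.500 M |  | 12 h |
| Friday's | 0.30 M | 0.150 M |  | 12 h |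
| Thursday's | 0.23 M | 0.242 M |  | 12 h |

| run | time / h | links / % |
|---|---|---|
| alder | 2.50 | 56.6 |
| alder | 5.00 | 75.5 |
| alder | 8.00 | 82.8 |
| alder | 10.0 | 85.0 |
| alder | 12.0 | 87.8 |
| cedar | 2.50 | 38.4 |
| cedar | 5.00 | 42.4 |
| cedar | 8.00 | 41.8 |
| cedar | 10.0 | 40.8 |
| cedar | 12.0 | 39.2 |
| larch | 1.00 | 41.0 |
| larch | 2.00 | 58.0 |
| larch | 3.00 | 67.3 |
| larch | 6.00 | 78.4 |
| larch | 12.0 | 82.4 |

(standard deviation of a reading: 0.5 percentage points)

- percentages count the first end groups that a species holds: one side product counts as two
- on the list of suspects stand: first end groups + second end groups -> links + by-product; first end groups + links -> side product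

* all flasks from highest to lowest amount of links, in percent of the first end groups charged, at 12 h (Tuesday's / Sunday's / Saturday's / Friday's / Thursday's)
* the amount of links, in percent of the first end groups charged of the flask you put first, at 12 h
* the amount of links, in percent of the first end groups charged of the flask you put last, at 12 h

Read the cedar table down its column: links climb to 42.4% at 5.00 h, then sink to 39.2% at 12.0 h. That fall of 3.2 percentage points stands well above the scatter of 0.5 points, so the eating is seen in the readings. Now set cedar beside alder, which has the same second charge: at 12.0 h alder reads 87.8%, more than cedar, with 0.11 M of first end groups against 0.39 M.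

The forecast read the ratio s = k2/k1, the selectivity factor, from cedar's peak as 0.18, and I take that reading. Both steps use first end groups, so if each runs in proportion to its two partners, then per first end group used, links lost over links made is s·L/B, with L the links and B the second end groups. In Saturday's, freeze B at its charge, since the first charge can use at most 16.0% of it. I take L to average about half the first charge, but each side product holds a made link and a first end group that would have become one, so the two factors cancel. Thus s times the first charge over the second, here 2.88%, is the loss share: the part of the first end groups charged that ends in side product. With B at its lowest it is 3.43%. My reckoning: once first end groups are used up, Saturday's links lie between 96.6% and 97.1%.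

The forecast gives Saturday's > Sunday's > Tuesday's > Thursday's > Friday's, with 96.9% (95.5% to 97.8%) on top and 31.5% (29.5% to 33.5%) last, and says of Saturday's: “large excess of second end groups, reaction complete”.

The flask gives Saturday's > Sunday's > Tuesday's > Thursday's > Friday's, with 96.7% and 30.8%. Saturday's ends with 0.00971% of first end groups, 84.3% of its second end groups and 3.25% side product, which lies between the loss shares 2.88% and 3.43%.

    first end groups + second end groups → links + by-product (k = 0.0290 L mol⁻¹ min⁻¹)
    first end groups + links → side product (k = 0.00550 L mol⁻¹ min⁻¹)

With 0.20 M of second end groups in place of Saturday's charge, the loss share grows to 7.20%, or 12.0% with B at its lowest. That flask gives 8.33% side product and 87.7% links, with 3.99% of first end groups still there.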